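**Retrosynthetic overview**

1. The C6 quaternary centre is made last, by catalytic asymmetric dearomative C‑prenylation of a lactone‑masked aromatic precursor; opening the resulting enol lactone frees the acid and the enolised triketone.
2. The lactone (C8–CH(Ph) bond, benzylic centre) comes from a chiral NHC/acyl azolium annulation of the C8–H phenol with 3‑phenylpropynal.
3. The C11 side chain comes from a C6 ortho‑quinone methide and 5‑methylhex‑5‑enal (enamine catalysis sets the chain centre), followed by an isopropylidene Wittig reaction.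
4. Key disconnection: chromanone C3–C4. The aldehyde carbon of an O‑[(S)‑but‑3‑en‑2‑yl] salicylaldehyde is used with reversed polarity, as an acyl anion (Breslow intermediate), and adds across the unactivated vinyl group; C2 comes from the chiral alcohol and C3 follows by equilibration.
5. Ring order: benzene ring (phloroglucinol) → dihydropyranone ring (hydroacylation) → transient lactol ring → δ‑lactone ring → dearomatisation of the benzene ring and lactone opening.

Assumption: the target is drawn as one tautomer of an enolised 2‑acylcyclohexane‑1,3,5‑trione; the tautomers interconvert, so delivering this constitution and configuration is taken as delivering the target.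

**Step 1**
Reactants: 1 phloroglucinol; 2 (R)-but-3-en-2-ol
Product: 3 5-[(2S)-but-3-en-2-yloxy]benzene-1,3-diol
Conditions: PPh3, DIAD, THF, 0 °C to rt (3 equiv of 1)
Reagents that add atoms: none
Why: Mitsunobu reaction, in which SN2 displacement of the activated alcohol by a phenol oxygen inverts the carbinol centre (R alcohol to S ether, the future C2), while a threefold excess of the symmetrical, water‑extractable triol 1 limits the reaction to mono‑etherification.

**Step 2**
Reactants: 3 5-[(2S)-but-3-en-2-yloxy]benzene-1,3-diol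
Product: 5 2-[(2S)-but-3-en-2-yloxy]-4,6-dihydroxybenzaldehyde, via iminium chloride 4 (not isolated)
Conditions: POCl3, DMF, MeCN, 0 °C to rt; then H2O, 50 °C
Reagents that add atoms: N,N-dimethylformamide CN(C)C=O; water O
Why: Vilsmeier–Haack formylation goes to one of the two equivalent positions ortho to the ether and para to a hydroxyl rather than to the single position between the hydroxyls, the usual outcome for phloroglucinol mono‑ethers, and does not touch the stereocentre.

**Step 3 (key step)**
Reactants: 5 2-[(2S)-but-3-en-2-yloxy]-4,6-dihydroxybenzaldehyde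
Product: 8 (2S,3S)-5,7-dihydroxy-2,3-dimethylchroman-4-one, via bis-TMS aldehyde 6 (not isolated), via bis-TMS chromanone 7 (not isolated)
Conditions: (Me3Si)2NH, cat. Me3SiCl, MeCN, 60 °C, evaporate; 3-(2,6-diisopropylphenyl)-4,5-dimethylthiazol-3-ium perchlorate (15 mol %), DBU (30 mol %), 1,4-dioxane, 110 °C; then K2CO3 (20 mol %), MeOH, rt
Reagents that add atoms: none
Why: NHC‑catalysed intramolecular hydroacylation of an unactivated alkene, in which the thiazolylidene turns the normally electrophilic aldehyde carbon into a nucleophilic Breslow intermediate (acyl anion equivalent) that adds to the internal vinyl carbon with concerted proton transfer to the terminus and closes the six‑membered ketone ring; C2 (S) is carried over from 3, C3 is equilibrated by DBU and K2CO3 to the more stable trans (3S) arrangement, and the transient silyl ethers keep the acidic phenols from protonating the carbene.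

**Step 4**
Reactants: 8 (2S,3S)-5,7-dihydroxy-2,3-dimethylchroman-4-one
Product: 9 (2S,3S)-5,7-dihydroxy-2,3-dimethyl-6-[(4-methylphenyl)sulfonylmethyl]chroman-4-one
Conditions: (CH2O)n (1.0 equiv), 4-MeC6H4SO2Na, HCO2H/H2O, rt
Reagents that add atoms: formaldehyde C=O; sodium 4-methylbenzenesulfinate [Na+].[O-]S(=O)c1ccc(C)cc1
Why: Three‑component sulfonylmethylation (hydroxymethylation, ortho‑quinone methide formation, S‑attack of sulfinate) is expected at C6, the carbon flanked by both hydroxyls and the usual site of C‑alkylation and aminomethylation in 5,7‑dihydroxychromanones, with one equivalent of formaldehyde to avoid double reaction.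

**Step 5**
Reactants: 10 2-methylpenta-1,4-diene
Product: 11 5-methylhex-5-enal
Conditions: Rh(acac)(CO)2 (0.5 mol %), Xantphos (1.5 mol %), CO/H2 (1:1, 10 bar), toluene, 70 °C
Reagents that add atoms: carbon monoxide [C-]#[O+]
Why: Rhodium‑catalysed hydroformylation with the wide‑bite‑angle diphosphine gives the linear aldehyde and reacts only at the monosubstituted alkene, the 1,1‑disubstituted alkene being much slower.

**Step 6**
Reactants: 9 (2S,3S)-5,7-dihydroxy-2,3-dimethyl-6-[(4-methylphenyl)sulfonylmethyl]chroman-4-one; 11 5-methylhex-5-enal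
Product: 13 (2S,3S,7R)-5,8-dihydroxy-2,3-dimethyl-7-(3-methylbut-3-en-1-yl)-2,3,7,8-tetrahydro-4H,6H-pyrano[3,2-g]chromen-4-one (lactol; both C8 epimers), via ortho-quinone methide 12 (not isolated)
Conditions: (S)-α,α-diphenylprolinol trimethylsilyl ether (20 mol %), NaHCO3, CH2Cl2/H2O, 0 °C (3 equiv of 11)
Reagents that add atoms: none
Why: Enamine‑catalysed asymmetric α‑alkylation, in which NaHCO3 expels sulfinate from 9 to give the ortho‑quinone methide 12, whose methylene carbon is attacked by the E‑enamine of 11 from the face not shielded by the diphenyl(silyloxy)methyl group, setting the R chain centre, and the aldehyde is stored as the lactol with O7, which protects that centre from epimerisation.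

**Step 7**
Reactants: 13 lactol (2S,3S,7R)-5,8-dihydroxy-2,3-dimethyl-7-(3-methylbut-3-en-1-yl)-2,3,7,8-tetrahydro-4H,6H-pyrano[3,2-g]chromen-4-one
Product: 14 (2S,3S)-5,7-dihydroxy-2,3-dimethyl-6-[(2R)-5-methyl-2-(2-methylprop-1-en-1-yl)hex-5-en-1-yl]chroman-4-one
Conditions: i-PrPPh3I, n-BuLi (5 equiv of ylide), THF, −78 to 0 °C; then aq. NH4Cl
Reagents that add atoms: isopropyltriphenylphosphonium iodide CC(C)[P+](c1ccccc1)(c1ccccc1)c1ccccc1.[I-]
Why: Wittig olefination of the open hydroxy‑aldehyde form of the lactol with the non‑stabilised isopropylidene ylide (excess to cover the acidic hydroxyls) gives the trisubstituted alkene at low temperature without epimerising the adjacent centre, while the ketone is inert as part of a phenoxide‑conjugated vinylogous carboxylate.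

**Step 8**
Reactants: 14 (2S,3S)-5,7-dihydroxy-2,3-dimethyl-6-[(2R)-5-methyl-2-(2-methylprop-1-en-1-yl)hex-5-en-1-yl]chroman-4-one; 15 3-phenylprop-2-ynal
Product: 16 (2S,3S,10R)-5-hydroxy-2,3-dimethyl-6-[(2R)-5-methyl-2-(2-methylprop-1-en-1-yl)hex-5-en-1-yl]-10-phenyl-2,3,9,10-tetrahydro-4H,8H-pyrano[2,3-f]chromene-4,8-dione
Conditions: cis-2-mesityl-5a,10b-dihydro-4H,6H-indeno[2,1-b][1,2,4]triazolo[4,3-d][1,4]oxazin-2-ium chloride (10 mol %, with the enantiomer chosen for the 10R lactone), toluene, 40 °C
Reagents that add atoms: none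
Why: Chiral NHC catalysis through an α,β‑unsaturated acyl azolium (internal redox of the ynal), in which the cinnamoyl azolium is captured at O7 and delivered to the only free ring carbon C8 by a Coates–Claisen‑type rearrangement followed by lactonisation, the aminoindanol‑derived catalyst blocking one face of the β carbon to set the R benzylic centre (the sense is checked on a model phenol).

**Step 9**
Reactants: 16 (2S,3S,10R)-5-hydroxy-2,3-dimethyl-6-[(2R)-5-methyl-2-(2-methylprop-1-en-1-yl)hex-5-en-1-yl]-10-phenyl-2,3,9,10-tetrahydro-4H,8H-pyrano[2,3-f]chromene-4,8-dione; 17 prenyl acetate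
Product: 19 (3R)-3-{(2S,3S,6S)-4-hydroxy-2,3-dimethyl-6-[(2R)-5-methyl-2-(2-methylprop-1-en-1-yl)hex-5-en-1-yl]-6-(3-methylbut-2-en-1-yl)-5,7-dioxo-3,5,6,7-tetrahydro-2H-chromen-8-yl}-3-phenylpropanoic acid, via dearomatised enol lactone 18 (not isolated)
Conditions: Pd2(dba)3 (2.5 mol %), (R,R)-DACH-phenyl Trost ligand (7.5 mol %), Cs2CO3, 1,4-dioxane, rt; then LiOH, THF/H2O, 0 °C; then 1 M HCl
Reagents that add atoms: lithium hydroxide [Li+].[OH-]
Why: Palladium‑catalysed asymmetric allylic dearomatisation (Tsuji–Trost type), in which the C5 phenoxide attacks the unsubstituted terminus of the prenyl–palladium complex through C6 (O‑prenylation is reversible and C8 is blocked), the chiral diphosphine selecting the face that gives 6S over the remote stereocentres (ligand antipode if mismatched), and hydroxide then opens the enol lactone to the acid and the enolised triketone.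

**Compound list**

1 | phloroglucinol (benzene-1,3,5-triol) | Oc1cc(O)cc(O)c1 | starting material
2 | (R)-but-3-en-2-ol | C=C[C@@H](C)O | starting material
3 | 5-[(2S)-but-3-en-2-yloxy]benzene-1,3-diol | C=C[C@H](C)Oc1cc(O)cc(O)c1 | intermediate
4 | N-{2-[(2S)-but-3-en-2-yloxy]-4,6-dihydroxybenzylidene}-N-methylmethanaminium chloride (iminium chloride) | C=C[C@H](C)Oc1cc(O)cc(O)c1C=[N+](C)C.[Cl-] | intermediate
5 | 2-[(2S)-but-3-en-2-yloxy]-4,6-dihydroxybenzaldehyde | C=C[C@H](C)Oc1cc(O)cc(O)c1C=O | intermediate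
6 | 2-[(2S)-but-3-en-2-yloxy]-4,6-bis(trimethylsilyloxy)benzaldehyde (bis-TMS aldehyde) | C=C[C@H](C)Oc1cc(O[Si](C)(C)C)cc(O[Si](C)(C)C)c1C=O | intermediate
7 | (2S,3S)-2,3-dimethyl-5,7-bis(trimethylsilyloxy)chroman-4-one (bis-TMS chromanone) | C[C@@H]1Oc2cc(O[Si](C)(C)C)cc(O[Si](C)(C)C)c2C(=O)[C@H]1C | intermediate
8 | (2S,3S)-5,7-dihydroxy-2,3-dimethylchroman-4-one | C[C@@H]1Oc2cc(O)cc(O)c2C(=O)[C@H]1C | intermediate
9 | (2S,3S)-5,7-dihydroxy-2,3-dimethyl-6-[(4-methylphenyl)sulfonylmethyl]chroman-4-one | C[C@@H]1Oc2cc(O)c(CS(=O)(=O)c3ccc(C)cc3)c(O)c2C(=O)[C@H]1C | intermediate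
10 | 2-methylpenta-1,4-diene | C=CCC(C)=C | starting material
11 | 5-methylhex-5-enal | C=C(C)CCCC=O | intermediate
12 | (2S,3S)-5-hydroxy-2,3-dimethyl-6-methylidene-2,3-dihydro-4H-chromene-4,7(6H)-dione (ortho-quinone methide) | C=C1C(=O)C=C2O[C@@H](C)[C@H](C)C(=O)C2=C1O | intermediate
13 | (2S,3S,7R)-5,8-dihydroxy-2,3-dimethyl-7-(3-methylbut-3-en-1-yl)-2,3,7,8-tetrahydro-4H,6H-pyrano[3,2-g]chromen-4-one (lactol of the C6–CH2–CH(R)–CHO aldehyde with O7; both C8 epimers) | C[C@@H]1Oc2cc3OC(O)[C@H](CCC(C)=C)Cc3c(O)c2C(=O)[C@H]1C | intermediate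
14 | (2S,3S)-5,7-dihydroxy-2,3-dimethyl-6-[(2R)-5-methyl-2-(2-methylprop-1-en-1-yl)hex-5-en-1-yl]chroman-4-one | C=C(C)CC[C@@H](C=C(C)C)Cc1c(O)cc2O[C@@H](C)[C@H](C)C(=O)c2c1O | intermediate
15 | 3-phenylprop-2-ynal | O=CC#Cc1ccccc1 | starting material
16 | (2S,3S,10R)-5-hydroxy-2,3-dimethyl-6-[(2R)-5-methyl-2-(2-methylprop-1-en-1-yl)hex-5-en-1-yl]-10-phenyl-2,3,9,10-tetrahydro-4H,8H-pyrano[2,3-f]chromene-4,8-dione (14 with a δ-lactone O7–C(=O)–CH2–CH(Ph)–C8) | C=C(C)CC[C@@H](C=C(C)C)Cc1c(O)c2C(=O)[C@@H](C)[C@H](C)Oc2c3c1OC(=O)C[C@@H]3c1ccccc1 | intermediate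
17 | prenyl acetate (3-methylbut-2-en-1-yl acetate) | CC(=O)OCC=C(C)C | starting material
18 | (2S,3S,6S,10R)-2,3-dimethyl-6-[(2R)-5-methyl-2-(2-methylprop-1-en-1-yl)hex-5-en-1-yl]-6-(3-methylbut-2-en-1-yl)-10-phenyl-2,3,9,10-tetrahydro-4H,8H-pyrano[2,3-f]chromene-4,5,8(6H)-trione (dearomatised enol lactone) | C=C(C)CC[C@@H](C=C(C)C)C[C@@]1(CC=C(C)C)C(=O)C2=C(O[C@@H](C)[C@H](C)C2=O)C2=C1OC(=O)C[C@@H]2c1ccccc1 | intermediate
19 | (3R)-3-{(2S,3S,6S)-4-hydroxy-2,3-dimethyl-6-[(2R)-5-methyl-2-(2-methylprop-1-en-1-yl)hex-5-en-1-yl]-6-(3-methylbut-2-en-1-yl)-5,7-dioxo-3,5,6,7-tetrahydro-2H-chromen-8-yl}-3-phenylpropanoic acid | C=C(C)CC[C@@H](C=C(C)C)C[C@@]1(CC=C(C)C)C(=O)C2=C(O)[C@@H](C)[C@H](C)OC2=C([C@H](CC(=O)O)c2ccccc2)C1=O | target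

**Step count and risks**

Total steps: 9. Longest linear sequence: 8 (steps 1–4 and 6–9, from 1 to 19); step 5 is a one‑step side branch.

The three steps most likely to fail:

- **Step 3.** The aldehyde is very electron‑rich and doubly ortho‑oxygenated, so Breslow intermediate formation may be slow; the silyl ethers may not survive; and C2 could erode at 110 °C. Fallback: the chromanone is made without the carbene. Phloroglucinol 1 is C‑acylated with tigloyl chloride (AlCl3, PhNO2) to (E)-2-methyl-1-(2,4,6-trihydroxyphenyl)but-2-en-1-one F1. F1 is closed by a quinidine‑catalysed asymmetric intramolecular oxa‑Michael addition (chlorobenzene, rt), followed by Et3N equilibration of C3 to trans. The route is rejoined at 8.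

- **Step 4.** Attack at C8 instead of C6, or double reaction, would give the wrong constitution. Fallback: the regiochemistry is enforced by masking O7. 8 is silylated at the non‑chelated 7‑hydroxyl (t-BuMe2SiCl, imidazole, DMF) to (2S,3S)-7-[tert-butyl(dimethyl)silyl]oxy-5-hydroxy-2,3-dimethylchroman-4-one F2. Sulfonylmethylation ((CH2O)n, 4-MeC6H4SO2Na, AcOH) can then proceed only ortho to the single free 5‑hydroxyl, giving (2S,3S)-7-[tert-butyl(dimethyl)silyl]oxy-5-hydroxy-2,3-dimethyl-6-[(4-methylphenyl)sulfonylmethyl]chroman-4-one F3. HCl in MeOH removes the silyl group, and the route is rejoined at 9.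

- **Step 9.** Ligand control over a quaternary centre remote from the other stereocentres may be poor, and some branched (reverse‑prenyl) product is possible. Fallback: the alkylation is run as an SN2 reaction on the ring‑opened polyanion under ion‑pair control. 16 is opened with aqueous KOH to the salt of (3R)-3-{(2S,3S)-5,7-dihydroxy-2,3-dimethyl-6-[(2R)-5-methyl-2-(2-methylprop-1-en-1-yl)hex-5-en-1-yl]-4-oxochroman-8-yl}-3-phenylpropanoic acid F4. In the same two‑phase mixture (toluene/aqueous KOH, 0 °C) this is C‑prenylated at C6 with prenyl bromide and N-(9-anthracenylmethyl)cinchonidinium bromide as chiral phase‑transfer catalyst, which can give only the linear prenyl group. Acidification gives 19 directly; the C6 epimers are separated by preparative HPLC if control is incomplete.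

**Further compounds**

F1 | step 3 | (E)-2-methyl-1-(2,4,6-trihydroxyphenyl)but-2-en-1-one | C/C=C(\C)C(=O)c1c(O)cc(O)cc1O
F2 | step 4 | (2S,3S)-7-[tert-butyl(dimethyl)silyl]oxy-5-hydroxy-2,3-dimethylchroman-4-one | C[C@@H]1Oc2cc(O[Si](C)(C)C(C)(C)C)cc(O)c2C(=O)[C@H]1C
F3 | step 4 | (2S,3S)-7-[tert-butyl(dimethyl)silyl]oxy-5-hydroxy-2,3-dimethyl-6-[(4-methylphenyl)sulfonylmethyl]chroman-4-one | C[C@@H]1Oc2cc(O[Si](C)(C)C(C)(C)C)c(CS(=O)(=O)c3ccc(C)cc3)c(O)c2C(=O)[C@H]1C
F4 | step 9 | (3R)-3-{(2S,3S)-5,7-dihydroxy-2,3-dimethyl-6-[(2R)-5-methyl-2-(2-methylprop-1-en-1-yl)hex-5-en-1-yl]-4-oxochroman-8-yl}-3-phenylpropanoic acid | C=C(C)CC[C@@H](C=C(C)C)Cc1c(O)c2C(=O)[C@@H](C)[C@H](C)Oc2c([C@H](CC(=O)O)c2ccccc2)c1O
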